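(The constants used here are those of an exercise; no experiment stands behind them.)

In a one-step world, with E binding Z in a single reversible step, the cold flask leads, because the binding constant rises from 10 M⁻¹ at 25 °C to 19.0 M⁻¹ at 10 °C. This flask has more steps: E turns into X, G feeds Z, X takes up Z to give X.Z, and Z also pairs with itself.

| flask | E | G | temperature | time | remark |
|---|---|---|---|---|---|
| maple | 2.0 M | 1.90 M | 25 °C | 15 min |  |
| elm | 2.0 M | 1.90 M | 10 °C | 15 min |  |
| ash | 2.0 M | 1.90 M |  | 15 min | at 10 °C until 5.0 min, from then on at 25 °C |

    X + Z ⇌ X.Z (K1 = 10 M⁻¹, k1 = 0.0023 M⁻¹ s⁻¹, Ea1 = 75.0 kJ mol⁻¹, ΔH1 = −30.0 kJ mol⁻¹)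
    E ⇌ X (K2 = 0.69, k2 = 0.21 s⁻¹, Ea2 = 68.0 kJ mol⁻¹, ΔH2 = 16.0 kJ mol⁻¹)
    G → Z (k3 = 0.023 s⁻¹, Ea3 = 87.0 kJ mol⁻¹)
    2 Z → Z2 (k4 = 3.7 × 10⁻⁴ M⁻¹ s⁻¹, Ea4 = 77.0 kJ mol⁻¹)
    (constants at 25 °C)

- a step written with two of one species runs at k times the square of its concentration and takes two of it each time
- constants are those at 25 °C; use the activation energies and enthalpies for any other temperature

- the best flask by amount of X.Z, in percent of the E charged; "all alike" if 1.5 percentage points covers them all (maple / elm / ash / all alike)
- amount of X.Z at the end, in percent of the E charged, maple
- amount of X.Z at the end, in percent of the E charged, elm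
- amount of X.Z at the end, in percent of the E charged, ash

For elm to beat maple, the binding step must come close to its equilibrium within the run, so the question is how long capture takes. The forward time of E to X is 4.76 s at 25 °C and 20.4 s at 10 °C, and the times below are much longer. X can therefore be taken as a fixed share of free E, 0.408 warm and 0.329 cold.

With Z held at its charge of 1.90 M, the concentration that sets the order, the loss of free E is pseudo-first-order. The capture time, one over the product of the binding rate constant, the X share and the Z charge, is 9.34 min at 25 °C. At 10 °C, where the rate constant falls to 0.201 of its warm value, it is 57.6 min.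

Elm's capture time is longer than its run of 15 min, so elm stands at 0.260 capture times, far from the opposite outcome. Maple stands at 1.61, and ash, with 5.0 min cold, at 1.16. The reckoning here therefore ranks maple, ash, elm. Taking Z at its full charge from the start gives ceilings of 79.9%, 68.6% and 22.9% of the E charged, and it commits to no closer figures.

The forecast names maple, with 44.4% for maple, 14.3% for elm and 40% for ash. These stand below those ceilings , and its hand steps ran “including the Z dimerisation loss and the reverse step”.

The flasks end at 45.5% in maple, 41.0% in ash and 14.3% in elm, so maple leads. Read at 150 min, elm holds 50.2% of the E charged as X.Z, more than the 44.0% in maple, and that reading stands at 2.60 elm capture times. A neighbour of maple charged with 1.1 M of G has its capture time stretched to 16.1 min, so its run spans 0.932 capture times, and at 15.0 min it holds 31.3% as X.Z.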